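**Strategy.** The two outer benzene rings (rings A and C) are each disconnected across two C–C bonds, back to the hexasubstituted central ring B carrying two buta-1,3-dien-2-yloxy arms. Each outer ring holds its ether oxygen on C1 and its hydroxyl on C4; a 2-oxydiene and a terminal ynone give exactly this para relationship, the acetyl carbon marking C4 for later oxygen insertion. One two-directional Diels–Alder reaction thus forms four C–C bonds and both outer carbocycles. The precursor is 1,4-dibromo-3,6-dimethoxybenzene with the dienyl ether groups on C2 and C5, obtained by methylenating a bis(acrylate), so that the crowded aryl–O–C bonds are made as esters.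

Key step: step 5

Remark: the target is achiral and has no stereocenters, so no stereocontrol is needed. Its central hydroquinone (ring B) is assumed to be air-sensitive and is liberated only in the last step, under reducing work-up.

Step 1
Reactants: 1 bromanil (tetrabromo-1,4-benzoquinone)
Product: 2 2,5-dibromo-3,6-dimethoxy-1,4-benzoquinone
Conditions: NaOMe (2.1 equiv), MeOH, 0 °C to rt
Reagents that add atoms: sodium methoxide, C[O-].[Na+]
Why: Two addition–elimination substitutions (vinylogous acyl substitution on a haloquinone) should replace one bromide on each enone half, because the first methoxy group deactivates the carbonyl it is conjugated with and sends the second methoxide to C5, the 2,5-pattern known for tetrahalo-1,4-benzoquinones.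

Step 2
Reactants: 2 2,5-dibromo-3,6-dimethoxy-1,4-benzoquinone
Product: 3 2,5-dibromo-3,6-dimethoxybenzene-1,4-diol
Conditions: Na2S2O4, EtOAc/H2O, rt, N2
Reagents that add atoms: none
Why: Dithionite reduction of a quinone to its hydroquinone is a two-electron reduction that should leave the C–Br bonds and the methyl ethers untouched.

Step 3
Reactants: 3 2,5-dibromo-3,6-dimethoxybenzene-1,4-diol; 4 acryloyl chloride
Product: 5 2,5-dibromo-3,6-dimethoxy-1,4-phenylene di(prop-2-enoate)
Conditions: acryloyl chloride (2.4 equiv in all), Et3N (3 equiv), BHT (cat.), CH2Cl2, −20 to 0 °C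
Reagents that add atoms: acryloyl chloride (second equivalent of 4), C=CC(Cl)=O
Why: O-Acylation (nucleophilic acyl substitution) of each of the two phenols by one molecule of the acid chloride should be fast even at the flanked hydroxyls, while low temperature and BHT suppress polymerization and conjugate addition of phenoxide to the acrylate.

Step 4
Reactants: 5 2,5-dibromo-3,6-dimethoxy-1,4-phenylene di(prop-2-enoate)
Product: 6 1,4-dibromo-2,5-bis(buta-1,3-dien-2-yloxy)-3,6-dimethoxybenzene
Conditions: Cp2TiMe2 (6 equiv), toluene/THF, 65 °C, dark; filtration through basic alumina (hexane, 1% Et3N)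
Reagents that add atoms: dimethyltitanocene Cp2TiMe2, C[Ti+2]C.c1cc[cH-]c1.c1cc[cH-]c1
Why: Petasis methylenation, in which Cp2TiMe2 loses methane to give Cp2Ti=CH2 that adds across each ester C=O and cycloreverts to the enol ether and Cp2Ti=O, is known for aryl esters and for acrylates (giving 2-oxydienes) and is neither acidic nor basic, so aryl bromides and methyl ethers should survive.

Step 5
Reactants: 6 1,4-dibromo-2,5-bis(buta-1,3-dien-2-yloxy)-3,6-dimethoxybenzene; 7 but-3-yn-2-one
Product: 8 1,4-bis[(4-acetylcyclohexa-1,4-dien-1-yl)oxy]-2,5-dibromo-3,6-dimethoxybenzene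
Conditions: but-3-yn-2-one (6 equiv in all), BHT (cat.), 2,6-di-tert-butyl-4-methylpyridine (5 mol%), toluene, 100 °C, sealed tube
Reagents that add atoms: but-3-yn-2-one (second equivalent of 7), CC(=O)C#C
Why: Each of the two 2-aryloxydiene arms should take up one molecule of the ynone in a concerted, asynchronous, normal-electron-demand [4+2] cycloaddition (diene HOMO, dienophile LUMO), the closest known reaction type being the thermal Diels–Alder reaction of 2-alkoxy- and 2-aryloxybuta-1,3-dienes with acetylenic ketones. Ring A and ring C each close by intermolecular cycloaddition, both ring bonds (diene C1 to the ynone β-carbon, diene C4 to the ynone α-carbon) forming in the same step and leaving a 1,4-cyclohexadiene. No stereocenter is created, since every new sp3 carbon is a CH2 group. The step needs "para" regiochemistry in both arms: the oxygen on diene C2 places the largest HOMO coefficient on C1, which bonds to the unsubstituted β-carbon of the ynone (largest LUMO coefficient), so the acetyl-bearing carbon ends 1,4 to the ether carbon. Neutral, anhydrous, radical-inhibited conditions with a hindered pyridine as acid scavenger protect the acid-labile enol-ether dienes, and the excess of volatile ynone drives both arms, which ring B keeps electronically and spatially independent, to completion.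

Step 6
Reactants: 8 1,4-bis[(4-acetylcyclohexa-1,4-dien-1-yl)oxy]-2,5-dibromo-3,6-dimethoxybenzene (crude, after evaporation of excess ynone)
Product: 9 1,4-bis(4-acetylphenoxy)-2,5-dibromo-3,6-dimethoxybenzene
Conditions: DDQ (2.2 equiv), toluene, rt
Reagents that add atoms: none
Why: DDQ dehydrogenation (hydride abstraction from a doubly allylic CH2, then proton loss) should aromatize each 1,4-cyclohexadiene under mild conditions and turn the labile enol-ether linkage into a robust diaryl ether.

Step 7
Reactants: 9 1,4-bis(4-acetylphenoxy)-2,5-dibromo-3,6-dimethoxybenzene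
Product: 11 1,4-dibromo-2,5-bis(4-hydroxyphenoxy)-3,6-dimethoxybenzene, via bis(acetate) 10 (not isolated)
Conditions: mCPBA, TFA (cat.), CH2Cl2, rt; aq. Na2SO3 wash; then K2CO3, MeOH, rt
Reagents that add atoms: mCPBA, OOC(=O)c1cccc(Cl)c1
Why: In the Baeyer–Villiger oxidation the electron-rich 4-aryloxyphenyl group should migrate in preference to methyl in the Criegee intermediate to give the aryl acetate, and base-catalysed methanolysis (transesterification) then frees each phenol.

Step 8
Reactants: 11 1,4-dibromo-2,5-bis(4-hydroxyphenoxy)-3,6-dimethoxybenzene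
Product: 12 1,4-dibromo-2,5-dimethoxy-3,6-bis(2,3,5-tribromo-4-hydroxyphenoxy)benzene
Conditions: Br2 (6.2 equiv), dry AcOH/CH2Cl2, 0 to 40 °C; aq. Na2S2O3
Reagents that add atoms: bromine, BrBr
Why: In this electrophilic aromatic bromination the free hydroxyl should take the first two bromines to both of its ortho carbons and the ether oxygen the third to one of its two equivalent ortho carbons, after which the last C–H of each ring is hindered and deactivated, while ring B has no free position and its methyl ethers keep it from oxidation to a quinone.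

Step 9
Reactants: 12 1,4-dibromo-2,5-dimethoxy-3,6-bis(2,3,5-tribromo-4-hydroxyphenoxy)benzene
Product: 13 2,5-dibromo-3,6-bis(2,3,5-tribromo-4-hydroxyphenoxy)benzene-1,4-diol (CNP0163357.0)
Conditions: BBr3 (8 equiv), CH2Cl2, −78 °C to rt; H2O, Na2S2O4 work-up under N2
Reagents that add atoms: none
Why: Lewis-acid ether cleavage with BBr3 should remove both methyl groups by bromide attack at the methyl carbon of the boron-complexed methoxy groups (SN2), whereas the diaryl ether bonds offer no sp3 carbon and survive, and the reducing aqueous work-up releases the hydroquinone without air oxidation.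

**Compound list**
1 | bromanil (tetrabromo-1,4-benzoquinone) | O=C1C(Br)=C(Br)C(=O)C(Br)=C1Br | starting material
2 | 2,5-dibromo-3,6-dimethoxy-1,4-benzoquinone | COC1=C(Br)C(=O)C(OC)=C(Br)C1=O | intermediate
3 | 2,5-dibromo-3,6-dimethoxybenzene-1,4-diol | COc1c(Br)c(O)c(OC)c(Br)c1O | intermediate
4 | acryloyl chloride | C=CC(Cl)=O | starting material
5 | 2,5-dibromo-3,6-dimethoxy-1,4-phenylene di(prop-2-enoate) | COc1c(Br)c(OC(=O)C=C)c(OC)c(Br)c1OC(=O)C=C | intermediate
6 | 1,4-dibromo-2,5-bis(buta-1,3-dien-2-yloxy)-3,6-dimethoxybenzene | COc1c(Br)c(OC(=C)C=C)c(OC)c(Br)c1OC(=C)C=C | intermediate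
7 | but-3-yn-2-one | CC(=O)C#C | starting material
8 | 1,4-bis[(4-acetylcyclohexa-1,4-dien-1-yl)oxy]-2,5-dibromo-3,6-dimethoxybenzene | COc1c(Br)c(OC2=CCC(C(C)=O)=CC2)c(OC)c(Br)c1OC1=CCC(C(C)=O)=CC1 | intermediate
9 | 1,4-bis(4-acetylphenoxy)-2,5-dibromo-3,6-dimethoxybenzene | COc1c(Br)c(Oc2ccc(C(C)=O)cc2)c(OC)c(Br)c1Oc1ccc(C(C)=O)cc1 | intermediate
10 | 1,4-bis(4-acetoxyphenoxy)-2,5-dibromo-3,6-dimethoxybenzene (bis(acetate)) | COc1c(Br)c(Oc2ccc(OC(C)=O)cc2)c(OC)c(Br)c1Oc1ccc(OC(C)=O)cc1 | intermediate
11 | 1,4-dibromo-2,5-bis(4-hydroxyphenoxy)-3,6-dimethoxybenzene | COc1c(Br)c(Oc2ccc(O)cc2)c(OC)c(Br)c1Oc1ccc(O)cc1 | intermediate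
12 | 1,4-dibromo-2,5-dimethoxy-3,6-bis(2,3,5-tribromo-4-hydroxyphenoxy)benzene | COc1c(Br)c(Oc2cc(Br)c(O)c(Br)c2Br)c(OC)c(Br)c1Oc1cc(Br)c(O)c(Br)c1Br | intermediate
13 | 2,5-dibromo-3,6-bis(2,3,5-tribromo-4-hydroxyphenoxy)benzene-1,4-diol (CNP0163357.0) | Oc1c(Br)cc(Oc2c(O)c(Br)c(Oc3cc(Br)c(O)c(Br)c3Br)c(O)c2Br)c(Br)c1Br | target

**Step count.** Total: 9 steps. Longest linear sequence: 9 steps (1 to 13).

**Steps most likely to fail, with fallbacks**

Step 5 (key cycloaddition). The dienes may be lost by acid-triggered hydrolysis or polymerization before both arms have reacted, the second arm may lag behind, or some cycloaddition may leak to the "meta" orientation. The fallback sets out from hydroquinone 3 and comes back to the route at diketone 9. It is a double nucleophilic aromatic substitution of the dipotassium salt of 3 on 4-fluoroacetophenone (K2CO3, DMSO, 130 °C, N2), a standard way to 4-aryloxyacetophenones. It should give 9 directly and bypasses 5, 6 and 8; it makes no compound outside the list.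

Step 4 (bis-methylenation). The acrylate double bonds may be consumed by polymerization on heating or by reaction of Cp2Ti=CH2 with the vinyl group instead of the carbonyl, and the diene may hydrolyse on titanium residues during isolation. The fallback sets out from hydroquinone 3 and comes back at bis(diene) 6. Compound 3 would be acylated with 3-chloropropanoyl chloride (pyridine, CH2Cl2, 0 °C) to 2,5-dibromo-3,6-dimethoxy-1,4-phenylene bis(3-chloropropanoate) F1. This saturated ester would be methylenated with Cp2TiMe2 (toluene/THF, 65 °C) to 1,4-dibromo-2,5-bis[(4-chlorobut-1-en-2-yl)oxy]-3,6-dimethoxybenzene F2. Double E2 dehydrochlorination (KOtBu, THF/DMSO, 0 °C to rt) would then unveil the second alkene of each arm under basic conditions, giving 6.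

Step 8 (hexabromination). The bromination may run unevenly, the slow third, ether-directed substitution lagging behind or overrunning to the fourth position in one ring, and moisture may cause oxidative loss of the aryloxy group through ipso attack para to the hydroxyl. The fallback sets out from bis(acetate) 10, which would be isolated after the peracid stage of step 7, and comes back at 12. With the phenols masked, Br2 (2.1 equiv), NaOAc, AcOH at rt should put one bromine ortho to the ether oxygen, the strongest donor, in each ring, giving 1,4-bis(4-acetoxy-2-bromophenoxy)-2,5-dibromo-3,6-dimethoxybenzene F3. Methanolysis (K2CO3, MeOH) would give 1,4-dibromo-2,5-bis(2-bromo-4-hydroxyphenoxy)-3,6-dimethoxybenzene F4. The facile ortho,ortho-dibromination of each phenol (Br2, 4.1 equiv, CH2Cl2/AcOH, 0 °C) would then give 12.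

**Further compounds**
F0 | step 5 | none | none
F1 | step 4 | 2,5-dibromo-3,6-dimethoxy-1,4-phenylene bis(3-chloropropanoate) | COc1c(Br)c(OC(=O)CCCl)c(OC)c(Br)c1OC(=O)CCCl
F2 | step 4 | 1,4-dibromo-2,5-bis[(4-chlorobut-1-en-2-yl)oxy]-3,6-dimethoxybenzene | COc1c(Br)c(OC(=C)CCCl)c(OC)c(Br)c1OC(=C)CCCl
F3 | step 8 | 1,4-bis(4-acetoxy-2-bromophenoxy)-2,5-dibromo-3,6-dimethoxybenzene | COc1c(Br)c(Oc2ccc(OC(C)=O)cc2Br)c(OC)c(Br)c1Oc1ccc(OC(C)=O)cc1Br
F4 | step 8 | 1,4-dibromo-2,5-bis(2-bromo-4-hydroxyphenoxy)-3,6-dimethoxybenzene | COc1c(Br)c(Oc2ccc(O)cc2Br)c(OC)c(Br)c1Oc1ccc(O)cc1Br
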